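**Retrosynthetic overview**
- The target is reached by O-demethylation of its mono-methyl ether, which comes from ortho/para dibromination of 3-bromo-2-(5-bromo-2-methoxyphenoxy)phenol, directed by the free OH of the tribromo ring.
- That phenol comes from aromatisation of 3-bromo-2-aryloxycyclohex-2-enone, made from 2-aryloxycyclohexane-1,3-dione. One C=O becomes the C–Br that lies meta to OH (out of reach of electrophilic bromination), the other becomes the phenol OH.
- The 1,3-dione comes from Dieckmann (intramolecular Claisen) closure of a δ-keto ester. Its carbon chain is assembled in the key C–C bond formation: intermolecular Michael addition of an aryloxy β-keto ester to ethyl acrylate, followed by Krapcho loss of the extra ester.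
- The β-keto ester comes from 5-bromo-2-methoxyphenol and ethyl 4-chloroacetoacetate, so the future diaryl ether oxygen is installed first as an alkyl aryl ether.
- Ring order: the monobromo ring is bought intact; the tribromo ring is built last as a carbocycle (Michael, then Dieckmann) and then aromatised.

Assumption: the target has no stereocentre and is achiral, so no enantiomer has to be controlled; intermediates 5, 9 and 10 carry stereocentres, are used as racemates, and lose them later.

**Route**

Step 1
Reactants: 1 5-bromo-2-methoxyphenol; 2 ethyl 4-chloro-3-oxobutanoate (ethyl 4-chloroacetoacetate)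
Product: 3 ethyl 4-(5-bromo-2-methoxyphenoxy)-3-oxobutanoate
Conditions: NaH (2.2 equiv), THF, 0 °C → 40 °C; then 1 M HCl
Reagents that add atoms: none
Why: Williamson-type SN2 displacement of the α-chloro ketone chloride by the sodium phenoxide, with the second equivalent of base holding the β-keto ester as its enolate so that C2 is not alkylated.

Step 2
Reactants: 3 ethyl 4-(5-bromo-2-methoxyphenoxy)-3-oxobutanoate; 4 ethyl acrylate
Product: 5 diethyl 2-[2-(5-bromo-2-methoxyphenoxy)acetyl]pentanedioate (racemic)
Conditions: NaOEt (0.1 equiv), EtOH, 4 (1.0 equiv) added slowly, 0 °C → rt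
Reagents that add atoms: none
Why: Intermolecular Michael addition in which catalytic ethoxide deprotonates only the doubly activated C2–H (pKa about 11) of the β-keto ester, which adds to the acrylate; the new stereocentre is racemic and is removed in step 3.

Step 3
Reactants: 5 diethyl 2-[2-(5-bromo-2-methoxyphenoxy)acetyl]pentanedioate
Product: 6 ethyl 6-(5-bromo-2-methoxyphenoxy)-5-oxohexanoate
Conditions: NaCl (1.2 equiv, promoter), DMSO/H2O, 150 °C
Reagents that add atoms: none
Why: Krapcho dealkoxycarbonylation removes only the ester that is β to the ketone, because the isolated terminal ester has no activating group and the aryl methyl ether is unactivated.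

Step 4
Reactants: 6 ethyl 6-(5-bromo-2-methoxyphenoxy)-5-oxohexanoate
Product: 7 2-(5-bromo-2-methoxyphenoxy)cyclohexane-1,3-dione
Conditions: t-BuOK (2.2 equiv), THF, 0 °C → rt; then 1 M HCl
Reagents that add atoms: none
Why: Dieckmann-type intramolecular Claisen condensation in which the aryloxy-substituted α-carbon, the most acidic CH, can only close a six-membered ring onto the ester, and deprotonation of the acidic 1,3-dione product drives the equilibrium.

Step 5
Reactants: 7 2-(5-bromo-2-methoxyphenoxy)cyclohexane-1,3-dione
Product: 8 3-bromo-2-(5-bromo-2-methoxyphenoxy)cyclohex-2-en-1-one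
Conditions: PPh3 (1.15 equiv), Br2 (1.1 equiv), MeCN, 0 °C; then 7, Et3N (1.15 equiv), rt
Reagents that add atoms: bromine, BrBr (delivered as Ph3PBr2)
Why: Piers conversion of a cyclic 1,3-dione into a β-bromo enone, in which the enol oxygen attacks Ph3PBr2 and bromide displaces Ph3P=O by addition–elimination, and the symmetry of 7 allows only one regioisomer.

Step 6
Reactants: 8 3-bromo-2-(5-bromo-2-methoxyphenoxy)cyclohex-2-en-1-one
Product: 9 3-bromo-2-(5-bromo-2-methoxyphenoxy)-6-(phenylselanyl)cyclohex-2-en-1-one (racemic)
Conditions: LDA (commercial solution, 1.1 equiv), THF, −78 °C; then PhSeCl (1.1 equiv), −78 °C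
Reagents that add atoms: phenylselanyl chloride, Cl[Se]c1ccccc1
Why: Kinetic α′-deprotonation of the enone by LDA at −78 °C and trapping of the lithium dienolate with PhSeCl (Reich α-selenenylation); the new C6 stereocentre is racemic and is destroyed in step 7.

Step 7
Reactants: 9 3-bromo-2-(5-bromo-2-methoxyphenoxy)-6-(phenylselanyl)cyclohex-2-en-1-one
Product: 12 3-bromo-2-(5-bromo-2-methoxyphenoxy)phenol, via selenoxide 10 (not isolated), via cyclohexadienone 11 (not isolated)
Conditions: 30% H2O2 (3 equiv), NaHCO3, CH2Cl2/H2O, 0 °C → rt
Reagents that add atoms: none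
Why: Oxidation of the selenide and spontaneous selenoxide syn-elimination give the cross-conjugated dienone, which tautomerises to the phenol under the driving force of aromaticity, while excess H2O2 converts the PhSeOH lost into inert benzeneseleninic acid.

Step 8
Reactants: 12 3-bromo-2-(5-bromo-2-methoxyphenoxy)phenol
Product: 14 3,4,6-tribromo-2-(5-bromo-2-methoxyphenoxy)phenol, via para-bromophenol 13 (not isolated)
Conditions: Br2 (2.05 equiv), NaOAc (2.2 equiv), AcOH/CH2Cl2, 0 °C → rt
Reagents that add atoms: bromine, BrBr
Why: Electrophilic aromatic bromination directed by the free OH to its only open para (C4) and ortho (C6) positions, the phenol ring being far more reactive than the methyl-ether ring, which already carries a deactivating bromine.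

Step 9
Reactants: 14 3,4,6-tribromo-2-(5-bromo-2-methoxyphenoxy)phenol
Product: 15 3,4,6-tribromo-2-(5-bromo-2-hydroxyphenoxy)phenol
Conditions: BBr3 (3 equiv), CH2Cl2, −78 °C → rt; then H2O
Reagents that add atoms: none
Why: Lewis-acid O-demethylation with BBr3 (bromide attacks the methyl group of the boron-complexed ether) cleaves only the alkyl aryl ether and leaves the diaryl ether and all C–Br bonds intact.

**Compound list**

1 | 5-bromo-2-methoxyphenol | COc1ccc(Br)cc1O | starting material
2 | ethyl 4-chloro-3-oxobutanoate | CCOC(=O)CC(=O)CCl | starting material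
3 | ethyl 4-(5-bromo-2-methoxyphenoxy)-3-oxobutanoate | CCOC(=O)CC(=O)COc1cc(Br)ccc1OC | intermediate
4 | ethyl acrylate | C=CC(=O)OCC | starting material
5 | diethyl 2-[2-(5-bromo-2-methoxyphenoxy)acetyl]pentanedioate (racemic) | CCOC(=O)CCC(C(=O)OCC)C(=O)COc1cc(Br)ccc1OC | intermediate
6 | ethyl 6-(5-bromo-2-methoxyphenoxy)-5-oxohexanoate | CCOC(=O)CCCC(=O)COc1cc(Br)ccc1OC | intermediate
7 | 2-(5-bromo-2-methoxyphenoxy)cyclohexane-1,3-dione (drawn as diketone, largely enolised) | O=C1CCCC(=O)C1Oc1cc(Br)ccc1OC | intermediate
8 | 3-bromo-2-(5-bromo-2-methoxyphenoxy)cyclohex-2-en-1-one | O=C1CCCC(Br)=C1Oc1cc(Br)ccc1OC | intermediate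
9 | 3-bromo-2-(5-bromo-2-methoxyphenoxy)-6-(phenylselanyl)cyclohex-2-en-1-one (racemic) | O=C1C([Se]c2ccccc2)CCC(Br)=C1Oc1cc(Br)ccc1OC | intermediate
10 | 3-bromo-2-(5-bromo-2-methoxyphenoxy)-6-(phenylseleninyl)cyclohex-2-en-1-one (selenoxide, racemic, not isolated) | O=C1C([Se](=O)c2ccccc2)CCC(Br)=C1Oc1cc(Br)ccc1OC | intermediate
11 | 3-bromo-2-(5-bromo-2-methoxyphenoxy)cyclohexa-2,5-dien-1-one (not isolated) | O=C1C=CCC(Br)=C1Oc1cc(Br)ccc1OC | intermediate
12 | 3-bromo-2-(5-bromo-2-methoxyphenoxy)phenol | Oc1cccc(Br)c1Oc1cc(Br)ccc1OC | intermediate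
13 | 3,4-dibromo-2-(5-bromo-2-methoxyphenoxy)phenol (not isolated) | Oc1ccc(Br)c(Br)c1Oc1cc(Br)ccc1OC | intermediate
14 | 3,4,6-tribromo-2-(5-bromo-2-methoxyphenoxy)phenol | Oc1c(Br)cc(Br)c(Br)c1Oc1cc(Br)ccc1OC | intermediate
15 | 3,4,6-tribromo-2-(5-bromo-2-hydroxyphenoxy)phenol (achiral) | Oc1ccc(Br)cc1Oc1c(O)c(Br)cc(Br)c1Br | target

**Summary**

Total step count: 9. Longest linear sequence: 9 steps (1 → 15).

Three steps most likely to fail:

Step 1. The chloro keto ester 2 can self-condense under base before the phenoxide alkylates it. Fallback: setting out from 1, O-alkylation with ethyl bromoacetate (K2CO3, acetone, reflux) gives ethyl 2-(5-bromo-2-methoxyphenoxy)acetate F1. A crossed Claisen condensation of this ester with the lithium enolate of ethyl acetate (LDA, EtOAc, 2.2 equiv of enolate, THF, −78 °C) then comes back to the route at 3.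

Step 6. The kinetic enolate of the β-bromo enone may suffer amide addition–elimination at C3, and selenium residues can damage the phenol formed in step 7. Fallback: setting out from 8, acid-mediated α′-bromination with phenyltrimethylammonium tribromide (THF, 0 °C) gives 3,6-dibromo-2-(5-bromo-2-methoxyphenoxy)cyclohex-2-en-1-one F2. Dehydrobromination with Li2CO3/LiBr in DMF at 120 °C and tautomerisation then comes back to the route at 12, bypassing steps 6 and 7.

Step 8. The second (ortho) bromination is the slower one and could be overtaken by bromination of the methoxy ring. Fallback: setting out from 12, the ortho bromine is installed first, while the phenol ring is most reactive, by amine-directed delivery (NBS 1.0 equiv, i-Pr2NH 10 mol%, CH2Cl2, 0 °C). This gives 3,6-dibromo-2-(5-bromo-2-methoxyphenoxy)phenol F3. The fast para-bromination with exactly 1.0 equiv of Br2 (AcOH/NaOAc, 0 °C) then comes back to the route at 14.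

**Further compounds**

F1 | step 1 | ethyl 2-(5-bromo-2-methoxyphenoxy)acetate | CCOC(=O)COc1cc(Br)ccc1OC
F2 | step 6 | 3,6-dibromo-2-(5-bromo-2-methoxyphenoxy)cyclohex-2-en-1-one (racemic) | O=C1C(Br)CCC(Br)=C1Oc1cc(Br)ccc1OC
F3 | step 8 | 3,6-dibromo-2-(5-bromo-2-methoxyphenoxy)phenol | Oc1c(Br)ccc(Br)c1Oc1cc(Br)ccc1OC
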